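**Strategy**

The γ-lactone (oxolan-2-one ring) is traced back, by removal of ring oxygen O1 (retro-Baeyer–Villiger), to a 2-substituted cyclobutanone and this to a keteniminium salt plus ethylene. The key step exploits the unbranched C3–C4 ethano unit lying between the lactone carbonyl C2 and the carbinol carbon C5: a keteniminium–olefin [2+2] cycloaddition makes the C2–C3 and C4–C5 bonds at once, a twofold-symmetric chiral pyrrolidine on nitrogen fixing C5. The precursor is an open-chain 3-(indol-3-yl)propanamide whose indole is tamed by a 2-ester; that ester carbon later becomes the methylene bridge to the second indole, and the C3 hydroxyl is added last, trans to the side chain.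

Key step: step 4

Remark on the chemistry: the enantiomer of the auxiliary used in step 1 is chosen so that the (S)-cyclobutanone is formed in step 4; the two enantiomers of the amine are equally available. Compounds 1, 2, 4, 7 and 15 are taken as purchased.

**Route**

Step 1
Reactants: 1 trans-2,5-dimethylpyrrolidine (one enantiomer); 2 acryloyl chloride
Product: 3 1-(trans-2,5-dimethylpyrrolidin-1-yl)prop-2-en-1-one
Conditions: Et3N (1.5 equiv), CH2Cl2, −20 → 0 °C
Reagents that add atoms: none
Why: N-acylation of the hindered secondary amine by the acid chloride (Schotten–Baumann type) should be fast in the cold, where aza-Michael addition to the product does not compete.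

Step 2
Reactants: 4 ethyl 1-methyl-1H-indole-2-carboxylate; 3 1-(trans-2,5-dimethylpyrrolidin-1-yl)prop-2-en-1-one
Product: 5 ethyl 3-[(E)-3-(trans-2,5-dimethylpyrrolidin-1-yl)-3-oxoprop-1-enyl]-1-methylindole-2-carboxylate
Conditions: Pd(OAc)2 (10 mol %), Cu(OAc)2 (2.0 equiv), DMF/DMSO 9:1, N2, 80 °C
Reagents that add atoms: none
Why: Fujiwara–Moritani (oxidative Heck) reaction: electrophilic palladation at C3, the only free pyrrole position of 4, then acrylamide insertion and β-hydride elimination should give the E-alkene, Cu(OAc)2 returning palladium to the divalent state.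

Step 3
Reactants: 5 ethyl 3-[(E)-3-(trans-2,5-dimethylpyrrolidin-1-yl)-3-oxoprop-1-enyl]-1-methylindole-2-carboxylate
Product: 6 ethyl 3-[3-(trans-2,5-dimethylpyrrolidin-1-yl)-3-oxopropyl]-1-methylindole-2-carboxylate
Conditions: H2 (1 atm), 10 % Pd/C, EtOAc, rt
Reagents that add atoms: none
Why: Heterogeneous catalytic hydrogenation should saturate the conjugated alkene while the indole nucleus, the ester and the amide stay untouched under these mild conditions.

Step 4
Reactants: 6 ethyl 3-[3-(trans-2,5-dimethylpyrrolidin-1-yl)-3-oxopropyl]-1-methylindole-2-carboxylate; 7 ethylene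
Product: 10 ethyl 1-methyl-3-{[(1S)-2-oxocyclobutyl]methyl}indole-2-carboxylate, via keteniminium triflate 8 (not isolated), via cyclobutaniminium triflate 9 (not isolated)
Conditions: Tf2O (1.1 equiv), 2,4,6-collidine (1.1 equiv), CH2Cl2, −30 °C; ethylene (10 bar), −30 °C → rt; then aq NaHCO3, 0 °C
Reagents that add atoms: water, O
Why: O-triflation of the tertiary amide and loss of the α-proton to collidine give the aldo-keteniminium triflate 8; ethylene attacks its central carbon (the later lactone carbonyl) and the terminal CH carbon closes onto the second ethylene carbon, so that both ring bonds arise in one asynchronous [2+2] event and the cyclobutaniminium salt 9 is hydrolysed to 10 on work-up. The closest known reaction is the keteniminium–olefin [2+2] cycloaddition, which, unlike the ketene version, engages unactivated ethylene and has been run with amides of twofold-symmetric pyrrolidines for asymmetric induction. The four-membered carbocycle is closed by intermolecular [2+2] cycloaddition (formally π2s+π2a), with no regiochemical alternative because ethylene is symmetric. The new CH stereocentre (later lactone C5) is controlled by the trans-dimethylpyrrolidine (the enantiomer that furnishes the (1S) product), whose symmetry leaves a single keteniminium geometry and shields one sense of ring closure. The step needs chemoselectivity of the cation for ethylene over the indole, secured by the 2-ester and the blocked C2 and C3 positions, and configurational integrity of the α-CH, secured by one equivalent of a weak hindered base, low temperature, ethylene pressure and cold bicarbonate hydrolysis.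

Step 5
Reactants: 10 ethyl 1-methyl-3-{[(1S)-2-oxocyclobutyl]methyl}indole-2-carboxylate
Product: 11 ethyl 1-methyl-3-{[(2S)-5-oxooxolan-2-yl]methyl}indole-2-carboxylate
Conditions: mCPBA (1.2 equiv), NaHCO3, CH2Cl2, 0 °C
Reagents that add atoms: mCPBA, O=C(OO)c1cccc(Cl)c1
Why: Baeyer–Villiger oxidation: the strained ketone should take up the peracid far faster than the ester-deactivated indole is oxidised, and the more substituted ring carbon migrates with retention, carrying the S configuration into lactone C5.

Step 6
Reactants: 11 ethyl 1-methyl-3-{[(2S)-5-oxooxolan-2-yl]methyl}indole-2-carboxylate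
Product: 13 1-methyl-3-{[(2S)-5-oxooxolan-2-yl]methyl}indole-2-carboxylic acid, via dilithium hydroxy dicarboxylate 12 (not isolated)
Conditions: LiOH (4 equiv), THF/H2O 3:1, 40 °C; then 1 M HCl to pH 2, rt
Reagents that add atoms: lithium hydroxide, [Li+].[OH-]
Why: Saponification should cleave the hindered aryl ester and open the lactone without touching the carbinol stereocentre, and acidification recloses the five-membered ring (lactonisation) while the aryl acid stays free.

Step 7
Reactants: 13 1-methyl-3-{[(2S)-5-oxooxolan-2-yl]methyl}indole-2-carboxylic acid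
Product: 14 (5S)-5-{[2-(hydroxymethyl)-1-methylindol-3-yl]methyl}oxolan-2-one
Conditions: BH3·THF (2.5 equiv), THF, 0 °C → rt; H2O quench
Reagents that add atoms: none
Why: Chemoselective borane reduction: the carboxylic acid is reduced through its acyloxyborane much faster than the γ-lactone, and the neutral work-up spares the acid-labile 2-indolylcarbinol.

Step 8
Reactants: 14 (5S)-5-{[2-(hydroxymethyl)-1-methylindol-3-yl]methyl}oxolan-2-one; 15 1-methylindole
Product: 16 (5S)-5-({1-methyl-2-[(1-methylindol-3-yl)methyl]indol-3-yl}methyl)oxolan-2-one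
Conditions: 1-methylindole (3 equiv), CF3CO2H (10 mol %), CH2Cl2, 0 °C → rt
Reagents that add atoms: none
Why: Friedel–Crafts alkylation: acid ionises the carbinol to a delocalised 2-indolylmethyl cation that can only be captured at its exocyclic carbon because C3 is blocked, and the excess 1-methylindole attacks through its nucleophilic C3.

Step 9
Reactants: 16 (5S)-5-({1-methyl-2-[(1-methylindol-3-yl)methyl]indol-3-yl}methyl)oxolan-2-one
Product: 18 chaetoindolone C [(3R,5R)-3-hydroxy-5-({1-methyl-2-[(1-methylindol-3-yl)methyl]indol-3-yl}methyl)oxolan-2-one], via potassium enolate 17 (not isolated)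
Conditions: KN(SiMe3)2 (1.2 equiv), THF, −78 °C; 2-(phenylsulfonyl)-3-phenyloxaziridine (1.3 equiv), −78 °C; aq NH4Cl
Reagents that add atoms: 2-(phenylsulfonyl)-3-phenyloxaziridine, O=S(=O)(c1ccccc1)N1OC1c1ccccc1
Why: Enolate hydroxylation with an N-sulfonyloxaziridine: the lactone enolate should be oxidised on the face anti to the bulky C5 side chain, setting the 3R centre trans to it, while the low temperature leaves the indoles untouched.

**Compound list**

1 | trans-2,5-dimethylpyrrolidine (one enantiomer; the structures do not show its hand, here or in 3, 5, 6, 8, 9 and F6) | CC1CCC(C)N1 | starting material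
2 | acryloyl chloride | C=CC(=O)Cl | starting material
3 | 1-(trans-2,5-dimethylpyrrolidin-1-yl)prop-2-en-1-one | C=CC(=O)N1C(C)CCC1C | intermediate
4 | ethyl 1-methyl-1H-indole-2-carboxylate | CCOC(=O)c1cc2ccccc2n1C | starting material
5 | ethyl 3-[(E)-3-(trans-2,5-dimethylpyrrolidin-1-yl)-3-oxoprop-1-enyl]-1-methylindole-2-carboxylate | CCOC(=O)c1c(/C=C/C(=O)N3C(C)CCC3C)c2ccccc2n1C | intermediate
6 | ethyl 3-[3-(trans-2,5-dimethylpyrrolidin-1-yl)-3-oxopropyl]-1-methylindole-2-carboxylate | CCOC(=O)c1c(CCC(=O)N3C(C)CCC3C)c2ccccc2n1C | intermediate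
7 | ethylene | C=C | starting material
8 | trans-1-{3-[2-(ethoxycarbonyl)-1-methylindol-3-yl]prop-1-enylidene}-2,5-dimethylpyrrolidinium triflate (keteniminium triflate) | CCOC(=O)c1c(CC=C=[N+]3C(C)CCC3C)c2ccccc2n1C.[O-]S(=O)(=O)C(F)(F)F | intermediate
9 | trans-1-[(2S)-2-{[2-(ethoxycarbonyl)-1-methylindol-3-yl]methyl}cyclobutylidene]-2,5-dimethylpyrrolidinium triflate (cyclobutaniminium triflate) | CCOC(=O)c1c(C[C@@H]4CCC4=[N+]3C(C)CCC3C)c2ccccc2n1C.[O-]S(=O)(=O)C(F)(F)F | intermediate
10 | ethyl 1-methyl-3-{[(1S)-2-oxocyclobutyl]methyl}indole-2-carboxylate | CCOC(=O)c1c(C[C@@H]3CCC3=O)c2ccccc2n1C | intermediate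
11 | ethyl 1-methyl-3-{[(2S)-5-oxooxolan-2-yl]methyl}indole-2-carboxylate | CCOC(=O)c1c(C[C@@H]3CCC(=O)O3)c2ccccc2n1C | intermediate
12 | dilithium (4S)-5-(2-carboxylato-1-methylindol-3-yl)-4-hydroxypentanoate | [Li+].[Li+].[O-]C(=O)c1c(C[C@@H](O)CCC([O-])=O)c2ccccc2n1C | intermediate
13 | 1-methyl-3-{[(2S)-5-oxooxolan-2-yl]methyl}indole-2-carboxylic acid | OC(=O)c1c(C[C@@H]3CCC(=O)O3)c2ccccc2n1C | intermediate
14 | (5S)-5-{[2-(hydroxymethyl)-1-methylindol-3-yl]methyl}oxolan-2-one | OCc1c(C[C@@H]3CCC(=O)O3)c2ccccc2n1C | intermediate
15 | 1-methylindole | Cn1ccc2ccccc21 | starting material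
16 | (5S)-5-({1-methyl-2-[(1-methylindol-3-yl)methyl]indol-3-yl}methyl)oxolan-2-one | Cn1cc(Cc2c(C[C@@H]3CCC(=O)O3)c3ccccc3n2C)c2ccccc21 | intermediate
17 | potassium (5S)-5-({1-methyl-2-[(1-methylindol-3-yl)methyl]indol-3-yl}methyl)-4,5-dihydrofuran-2-olate (potassium enolate) | Cn1cc(Cc2c(C[C@@H]3CC=C([O-])O3)c3ccccc3n2C)c2ccccc21.[K+] | intermediate
18 | chaetoindolone C, (3R,5R)-3-hydroxy-5-({1-methyl-2-[(1-methylindol-3-yl)methyl]indol-3-yl}methyl)oxolan-2-one | Cn1cc(Cc2c(C[C@@H]3C[C@@H](O)C(=O)O3)c3ccccc3n2C)c2ccccc21 | target

**Step count and risk**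

Total step count: 9. Longest linear sequence: 9 (from 1 through 3, 5, 6, 10, 11, 13, 14 and 16 to 18).

Steps most likely to fail:

1. Step 4 (key step). The keteniminium may be intercepted by the indole nucleus or by its own ester before ethylene adds, the α-stereocentre of 9 or 10 may epimerise through the enamine or enol, and facial control by the auxiliary may be low. The fallback takes C5 from an enantiopure epoxide and bypasses the cyclobutanone. It sets out from 4: iodination (N-iodosuccinimide, DMF, rt) should give ethyl 3-iodo-1-methylindole-2-carboxylate F1. Iodine–magnesium exchange (i-PrMgCl·LiCl, THF, −40 °C) gives the ester-tolerant [2-(ethoxycarbonyl)-1-methylindol-3-yl]magnesium chloride F2. Under CuI catalysis (10 mol %, −30 °C) this opens methyl 3-[(2S)-oxiran-2-yl]propanoate F3, obtained by hydrolytic kinetic resolution of the racemic epoxide, at its terminal carbon. The resulting chloromagnesium (S)-alkoxide F4 lactonises on warming with loss of methoxide, and the route is rejoined at 11.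

2. Step 2. Palladation of the ester-deactivated indole at C3 may be too slow, so that the catalyst precipitates before turnover. The fallback builds the chain by carbonyl olefination. From 4, Vilsmeier–Haack formylation (POCl3, DMF, 60 °C) should give ethyl 3-formyl-1-methylindole-2-carboxylate F5. Horner–Wadsworth–Emmons reaction with diethyl [2-(trans-2,5-dimethylpyrrolidin-1-yl)-2-oxoethyl]phosphonate F6 (from 1 and diethylphosphonoacetic acid by carbodiimide coupling) and NaH in THF returns the E-alkene 5.

3. Step 9. The enolate may be oxidised with poor facial selectivity, attack syn to the side chain giving the cis epimer. The fallback corrects the centre by inversion instead of by facial control. From 16 the hydroxylation is run as before and the epimers are separated. The cis epimer (3S,5R)-3-hydroxy-5-({1-methyl-2-[(1-methylindol-3-yl)methyl]indol-3-yl}methyl)oxolan-2-one F7 undergoes Mitsunobu inversion (4-nitrobenzoic acid, PPh3, diisopropyl azodicarboxylate, THF, 0 °C) to the (3R,5R)-5-({1-methyl-2-[(1-methylindol-3-yl)methyl]indol-3-yl}methyl)-2-oxooxolan-3-yl 4-nitrobenzoate F8. Methanolysis of the activated aryl ester (K2CO3, MeOH, 0 °C, then brief acidification to reclose any opened lactone) delivers 18.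

**Further compounds**

F1 | step 4 | ethyl 3-iodo-1-methylindole-2-carboxylate | CCOC(=O)c1c(I)c2ccccc2n1C
F2 | step 4 | [2-(ethoxycarbonyl)-1-methylindol-3-yl]magnesium chloride | CCOC(=O)c1c([Mg]Cl)c2ccccc2n1C
F3 | step 4 | methyl 3-[(2S)-oxiran-2-yl]propanoate | COC(=O)CC[C@H]1CO1
F4 | step 4 | chloromagnesium (4S)-5-[2-(ethoxycarbonyl)-1-methylindol-3-yl]-1-methoxy-1-oxopentan-4-olate | CCOC(=O)c1c(C[C@@H](O[Mg]Cl)CCC(=O)OC)c2ccccc2n1C
F5 | step 2 | ethyl 3-formyl-1-methylindole-2-carboxylate | CCOC(=O)c1c(C=O)c2ccccc2n1C
F6 | step 2 | diethyl [2-(trans-2,5-dimethylpyrrolidin-1-yl)-2-oxoethyl]phosphonate | CCOP(=O)(OCC)CC(=O)N1C(C)CCC1C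
F7 | step 9 | (3S,5R)-3-hydroxy-5-({1-methyl-2-[(1-methylindol-3-yl)methyl]indol-3-yl}methyl)oxolan-2-one | Cn1cc(Cc2c(C[C@@H]3C[C@H](O)C(=O)O3)c3ccccc3n2C)c2ccccc21
F8 | step 9 | (3R,5R)-5-({1-methyl-2-[(1-methylindol-3-yl)methyl]indol-3-yl}methyl)-2-oxooxolan-3-yl 4-nitrobenzoate | Cn1cc(Cc2c(C[C@@H]3C[C@@H](OC(=O)c4ccc(cc4)[N+](=O)[O-])C(=O)O3)c3ccccc3n2C)c2ccccc21
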